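**Retrosynthetic overview**

- Marchantinquinone ⇐ its ring-C benzyl ether (hydrogenolysis, re-oxidation) ⇐ Dötz benzannulation–oxidation of an 18-membered macrocyclic aryl alkynyl ether with pentacarbonyl[methoxy(vinyl)carbene]chromium.
- Enabling feature: ring B is a 2-aryloxy-3-alkyl-1,4-benzoquinone whose C-5 and C-6 are bare CH. C-2 (O to ring D) and C-3 (CH2CH2 to ring A) are the two carbons of an alkyne already held in the macrocycle, C-4/C-5/C-6 are the carbene carbon with its vinyl group, and C-1 is a CO ligand. Because C-1 and C-4 both end as C=O, either orientation of alkyne uptake gives the same quinone.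
- Macrocyclic ynol ether ⇐ macrocyclic α-aryloxy ketone (enol triflate, elimination) ⇐ phenoxide/α-chloroketone etherification that closes the 18-membered ring at the O–CH2 bond.
- Seco chloroketone ⇐ Weinreb amide ⇐ Wittig (ring-C aldehyde + ring-D ylide) and hydrogenation, Heck (ring-A bromide + acrylamide), Ullmann ether (ring-C phenol + ring-A iodide).
- Order of rings: A, C and D are bought; the macrocycle is closed in step 7; quinone ring B is built in step 10.

Key step: step 10

Remark: ring A = para-phenylene ring, ring B = quinone ring, ring C = ring bearing the free phenol, ring D = meta-phenylene ring bound to the quinone oxygen. The target has no stereocentre. The stilbene bond of 9 is taken as an E/Z mixture (no geometry in its SMILES) because step 5 removes it.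

**Route**

Step 1
Reactants: 1 3-hydroxybenzyl alcohol
Product: 2 (3-hydroxybenzyl)triphenylphosphonium bromide
Conditions: Ph3P·HBr, MeCN, reflux
Reagents that add atoms: triphenylphosphine hydrobromide, [Br-].[PH+](c1ccccc1)(c1ccccc1)c1ccccc1
Why: Phosphonium salt formation by acid-assisted displacement of the benzylic hydroxyl by triphenylphosphine; the meta phenol needs no protection.

Step 2
Reactants: 3 4-(benzyloxy)-3-hydroxybenzaldehyde; 4 1-bromo-4-iodobenzene
Product: 5 4-(benzyloxy)-3-(4-bromophenoxy)benzaldehyde
Conditions: CuI (10 mol %), N,N-dimethylglycine hydrochloride (30 mol %), Cs2CO3, 1,4-dioxane, 90 °C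
Reagents that add atoms: none
Why: Ullmann-type diaryl ether synthesis; the copper catalyst with an amino-acid ligand should couple the phenol at the C–I bond below the temperature at which the C–Br bond reacts, and the aldehyde is tolerated.

Step 3
Reactants: 5 4-(benzyloxy)-3-(4-bromophenoxy)benzaldehyde; 6 N-methoxy-N-methylacrylamide
Product: 7 (E)-3-{4-[2-(benzyloxy)-5-formylphenoxy]phenyl}-N-methoxy-N-methylprop-2-enamide
Conditions: Pd(OAc)2 (5 mol %), P(o-tol)3 (10 mol %), Et3N, DMF, 100 °C
Reagents that add atoms: none
Why: Mizoroki–Heck reaction of the aryl bromide with the acrylamide should give the E-cinnamoyl Weinreb amide (syn insertion, syn β-hydride elimination); the geometry is of no later consequence.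

Step 4
Reactants: 7 (E)-3-{4-[2-(benzyloxy)-5-formylphenoxy]phenyl}-N-methoxy-N-methylprop-2-enamide; 2 (3-hydroxybenzyl)triphenylphosphonium bromide
Product: 9 (E)-3-{4-[2-(benzyloxy)-5-[2-(3-hydroxyphenyl)ethenyl]phenoxy]phenyl}-N-methoxy-N-methylprop-2-enamide (stilbene bond E/Z), via phosphonium ylide 8 (not isolated)
Conditions: 2, KOtBu (2.2 equiv), THF, 0 °C; then 7, 0 °C to rt; aq. NH4Cl
Reagents that add atoms: none
Why: Wittig olefination; the semi-stabilised ylide 8 (second equivalent of base for the phenol) should attack only the aldehyde, since the Weinreb amide and the enamide are far less electrophilic, and the E/Z mixture is acceptable because step 5 saturates the bond.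

Step 5
Reactants: 9 stilbene Weinreb amide from step 4
Product: 10 3-{4-[2-(benzyloxy)-5-[2-(3-hydroxyphenyl)ethyl]phenoxy]phenyl}-N-methoxy-N-methylpropanamide
Conditions: H2 (1 atm), 10% Pd/C, 2,2'-bipyridyl (0.5 equiv), EtOAc–MeOH, rt
Reagents that add atoms: none
Why: Heterogeneous hydrogenation with Pd/C poisoned by a nitrogen base should saturate both C=C bonds while hydrogenolysis of the phenolic benzyl ether and of the N–O bond is suppressed.

Step 6
Reactants: 10 bibenzyl Weinreb amide from step 5
Product: 11 1-chloro-4-{4-[2-(benzyloxy)-5-[2-(3-hydroxyphenyl)ethyl]phenoxy]phenyl}butan-2-one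
Conditions: MeLi·LiBr (1.0 equiv), THF, −78 °C; ICH2Cl (3 equiv), then MeLi·LiBr (2.5 equiv) dropwise, −78 °C; AcOH, −78 °C to rt
Reagents that add atoms: chloroiodomethane, ClCI
Why: Homologation of a Weinreb amide with chloromethyllithium (carbenoid from iodine–lithium exchange); the chelated tetrahedral adduct should survive until the acidic quench and so give the α-chloroketone without over-addition, the phenol being masked as its lithium phenoxide.

Step 7
Reactants: 11 seco chloroketone from step 6
Product: 12 macrocyclic α-aryloxy ketone (18-membered ring: ring D–O–CH2–C(=O)–CH2CH2–ring A–O–ring C–CH2CH2–ring D; OBn on ring C)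
Conditions: Cs2CO3 (3 equiv), NaI (0.2 equiv), MeCN, 60 °C, slow addition of 11 (final 2 mM)
Reagents that add atoms: none
Why: Intramolecular Williamson etherification of a caesium phenoxide with the reactive α-haloketone (iodide catalysis, high dilution) should close the 18-membered ring at the O–CH2 bond, a ring more flexible than the target because ring B is not yet present.

Step 8
Reactants: 12 macrocyclic α-aryloxy ketone
Product: 14 macrocyclic aryl ynol ether (ring D–O–C≡C–CH2CH2–ring A in the 18-membered ring), via enol triflate 13 (not isolated)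
Conditions: LiN(SiMe3)2 (1.1 equiv), THF, −78 °C; PhNTf2 (1.1 equiv), −78 to 0 °C; then KOtBu (2.5 equiv), −78 to 0 °C
Reagents that add atoms: none
Why: Ynol ether synthesis from an α-aryloxy ketone; kinetic deprotonation at the more acidic O–CH2 position and O-triflation should give the Z-enol triflate 13 (lithium chelated by the aryloxy oxygen), from which KOtBu removes the vinylic hydrogen anti to the triflate (E2 elimination).

Step 9
Reactants: 15 hexacarbonylchromium Cr(CO)6; 16 tetravinyltin Sn(CH=CH2)4
Product: 19 pentacarbonyl[methoxy(vinyl)carbene]chromium, via vinyllithium 17 (not isolated), via lithium acylchromate 18 (not isolated)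
Conditions: Sn(CH=CH2)4, MeLi, Et2O, 0 °C; Cr(CO)6, Et2O, 0 °C to rt; then Me3OBF4, CH2Cl2–H2O, 0 °C; used at once as a cold solution
Reagents that add atoms: trimethyloxonium tetrafluoroborate, C[O+](C)C.F[B-](F)(F)F
Why: Fischer carbene synthesis; vinyllithium from tin–lithium exchange adds to a CO ligand and the acylchromate is O-methylated by the oxonium salt.

Step 10
Reactants: 14 macrocyclic aryl ynol ether; 19 pentacarbonyl[methoxy(vinyl)carbene]chromium
Product: 21 O-benzylmarchantinquinone (the target with the ring-C phenol as benzyl ether), via hydroquinone monomethyl ether 20 (not isolated)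
Conditions: 19 (2.5 equiv), THF (0.02 M), 55 °C, Ar; then (NH4)2Ce(NO3)6 (7 equiv), MeCN–H2O, 0 °C
Reagents that add atoms: water, O
Why: Proposed new method: the electron-rich ynol ether should attack the electrophilic carbene carbon of 19 through its alkyl-bearing β-carbon and insert into the Cr=C bond (first new ring bond, C-3 to C-4), the aryloxy-stabilised dienylcarbene so formed should insert a CO ligand at the aryloxy-bearing carbon to give a chromium-bound dienylketene, and thermal disrotatory 6π-electrocyclisation of this ketene onto the vinyl terminus (second new ring bond, C-1 to C-6, which closes the six-membered ring B) followed by tautomerisation should give 20, which tetravalent cerium oxidises in the same flask to the para-quinone with loss of methanol and of the metal. The closest known reactions are the Dötz benzannulation of alkenyl(alkoxy)carbene chromium complexes with alkyl- and aryl-substituted alkynes under oxidative work-up to 1,4-benzoquinones, the insertion of ynamines into Fischer carbenes, and the benzannulation of preformed dienylcarbene complexes; an aryl alkynyl ether held in a macrocycle goes beyond them. No stereocentre is formed. The step needs benzannulation to win over cyclobutenone or furan formation and over polymerisation of 19: an alkenyl carbene loses no aromaticity on cyclisation, THF and low concentration favour CO insertion, and 19 is used in excess; the orientation of insertion needs no control, because C-5 and C-6 both carry hydrogen and C-1 and C-4 both end as carbonyl groups.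

Step 11
Reactants: 21 O-benzylmarchantinquinone
Product: 23 marchantinquinone, via hydroquinone 22 (not isolated)
Conditions: H2 (1 atm), 10% Pd/C, EtOAc, rt; filter; then Ag2O, Na2SO4, Et2O, rt
Reagents that add atoms: none
Why: Hydrogenolysis of the aryl benzyl ether (the quinone is reduced to hydroquinone 22 at the same time) followed by Ag2O, which should re-oxidise the hydroquinone but not the ring-C phenol; no stereocentre is involved.

**Compound list**

1 | 3-hydroxybenzyl alcohol | OCc1cccc(O)c1 | starting material
2 | (3-hydroxybenzyl)triphenylphosphonium bromide | [Br-].Oc1cccc(C[P+](c2ccccc2)(c2ccccc2)c2ccccc2)c1 | intermediate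
3 | 4-(benzyloxy)-3-hydroxybenzaldehyde | O=Cc1ccc(OCc2ccccc2)c(O)c1 | starting material
4 | 1-bromo-4-iodobenzene | Brc1ccc(I)cc1 | starting material
5 | 4-(benzyloxy)-3-(4-bromophenoxy)benzaldehyde | O=Cc1ccc(OCc2ccccc2)c(Oc2ccc(Br)cc2)c1 | intermediate
6 | N-methoxy-N-methylacrylamide | C=CC(=O)N(C)OC | starting material
7 | (E)-3-{4-[2-(benzyloxy)-5-formylphenoxy]phenyl}-N-methoxy-N-methylprop-2-enamide | O=Cc1ccc(OCc2ccccc2)c(Oc2ccc(/C=C/C(=O)N(C)OC)cc2)c1 | intermediate
8 | potassium 3-[(triphenylphosphoranylidene)methyl]phenolate (ylide) | [K+].[O-]c1cccc(C=P(c2ccccc2)(c2ccccc2)c2ccccc2)c1 | intermediate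
9 | (E)-3-{4-[2-(benzyloxy)-5-[2-(3-hydroxyphenyl)ethenyl]phenoxy]phenyl}-N-methoxy-N-methylprop-2-enamide (stilbene bond E/Z mixture) | Oc1cccc(C=Cc2ccc(OCc3ccccc3)c(Oc3ccc(/C=C/C(=O)N(C)OC)cc3)c2)c1 | intermediate
10 | 3-{4-[2-(benzyloxy)-5-[2-(3-hydroxyphenyl)ethyl]phenoxy]phenyl}-N-methoxy-N-methylpropanamide | Oc1cccc(CCc2ccc(OCc3ccccc3)c(Oc3ccc(CCC(=O)N(C)OC)cc3)c2)c1 | intermediate
11 | 1-chloro-4-{4-[2-(benzyloxy)-5-[2-(3-hydroxyphenyl)ethyl]phenoxy]phenyl}butan-2-one | Oc1cccc(CCc2ccc(OCc3ccccc3)c(Oc3ccc(CCC(=O)CCl)cc3)c2)c1 | intermediate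
12 | macrocyclic α-aryloxy ketone (18-membered; ring D–O–CH2–C(=O)–CH2CH2–ring A) | O=C1COc2cccc(c2)CCc2ccc(OCc3ccccc3)c(c2)Oc2ccc(CC1)cc2 | intermediate
13 | macrocyclic Z-enol triflate (ring D–O–CH=C(OTf)–CH2CH2–ring A) | FC(F)(F)S(=O)(=O)O/C1=C\Oc2cccc(c2)CCc2ccc(OCc3ccccc3)c(c2)Oc2ccc(CC1)cc2 | intermediate
14 | macrocyclic aryl ynol ether (ring D–O–C≡C–CH2CH2–ring A) | C1#COc2cccc(c2)CCc2ccc(OCc3ccccc3)c(c2)Oc2ccc(CC1)cc2 | intermediate
15 | hexacarbonylchromium | O=C=[Cr](=C=O)(=C=O)(=C=O)(=C=O)=C=O | starting material
16 | tetravinyltin | C=C[Sn](C=C)(C=C)C=C | starting material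
17 | vinyllithium | [Li]C=C | intermediate
18 | lithium pentacarbonyl(acryloyl)chromate (acylchromate) | [Li+].[O-]C(C=C)=[Cr](=C=O)(=C=O)(=C=O)(=C=O)=C=O | intermediate
19 | pentacarbonyl[methoxy(vinyl)carbene]chromium | COC(C=C)=[Cr](=C=O)(=C=O)(=C=O)(=C=O)=C=O | intermediate
20 | hydroquinone monomethyl ether of O-benzylmarchantinquinone (OH next to the aryloxy carbon, OMe next to the alkyl carbon) | COc1ccc(O)c2c1CCc1ccc(cc1)Oc1cc(ccc1OCc1ccccc1)CCc1cccc(c1)O2 | intermediate
21 | O-benzylmarchantinquinone | O=C1C=CC(=O)C2=C1CCc1ccc(cc1)Oc1cc(ccc1OCc1ccccc1)CCc1cccc(c1)O2 | intermediate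
22 | marchantinquinone hydroquinone (ring B as 1,4-dihydroxyarene) | Oc1ccc(O)c2c1CCc1ccc(cc1)Oc1cc(ccc1O)CCc1cccc(c1)O2 | intermediate
23 | marchantinquinone | O=C1C=CC(=O)C2=C1CCc1ccc(cc1)Oc1cc(ccc1O)CCc1cccc(c1)O2 | target

**Step count**

Total: 11 steps. Longest linear sequence: 9 steps (steps 2, 3, 4, 5, 6, 7, 8, 10, 11 from compound 3).

**Three steps most likely to fail**

Step 10. The vinylcarbene complex may polymerise faster than it takes up the alkyne, the aryloxy-stabilised insertion product may fail to insert CO, or the ynol ether may add across the vinyl group instead of the carbene carbon. The fallback uses known chemistry and sets out from 14. Heating with cyclobut-2-enone in toluene at 80 °C should effect a Danheiser benzannulation (ring opening to vinylketene, [2+2] addition to the ynol ether, 4π opening, 6π closure) and give the macrocyclic 2-alkyl-3-aryloxyphenol F1. Its free para position is then oxidised with Fremy's salt, (KSO3)2NO, in phosphate-buffered aqueous acetone to the para-quinone, and the route is rejoined at 21.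

Step 8. Deprotonation may occur on the CH2CH2 side instead of the O–CH2 side, or the base may isomerise the macrocyclic alkyne to an allenyl ether during the elimination. The fallback sets out from 10. Reduction of the Weinreb amide with i-Bu2AlH should give the aldehyde F2, and Corey–Fuchs olefination (CBr4, PPh3) the 1,1-dibromoalkene F3. Copper-catalysed intramolecular vinylic C–O coupling with the ring-D phenol (CuI, 2,2'-bipyridyl, K3PO4, toluene, 110 °C, high dilution) should then close the macrocycle as the Z-bromoenol ether F4. KOtBu eliminates hydrogen bromide, and the route is rejoined at 14, with steps 6 to 8 bypassed.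

Step 7. Intermolecular etherification to oligomers may outrun ring closure, or the base may cause self-condensation of the chloroketone. The fallback sets out from 10. MeMgBr should give the methyl ketone F5. Trifluoroacetylation of its kinetic enolate (LiN(SiMe3)2, CF3CO2CH2CF3) should give the trifluoroacetyl ketone F6, and detrifluoroacetylative diazo transfer (MsN3, Et3N, H2O, MeCN) the diazoketone F7. Rh2(OAc)4-catalysed intramolecular O–H insertion of the carbenoid into the ring-D phenol under slow addition should close the same 18-membered ring under neutral conditions, and the route is rejoined at 12.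

Further compounds
F1 | step 10 | macrocyclic 2-alkyl-3-aryloxyphenol (ring B as phenol, OH next to the alkyl carbon) | Oc1cccc2c1CCc1ccc(cc1)Oc1cc(ccc1OCc1ccccc1)CCc1cccc(c1)O2
F2 | step 8 | 3-{4-[2-(benzyloxy)-5-[2-(3-hydroxyphenyl)ethyl]phenoxy]phenyl}propanal | Oc1cccc(CCc2ccc(OCc3ccccc3)c(Oc3ccc(CCC=O)cc3)c2)c1
F3 | step 8 | 3-{2-[4-(benzyloxy)-3-[4-(4,4-dibromobut-3-enyl)phenoxy]phenyl]ethyl}phenol | Oc1cccc(CCc2ccc(OCc3ccccc3)c(Oc3ccc(CCC=C(Br)Br)cc3)c2)c1
F4 | step 8 | macrocyclic Z-bromoenol ether (ring D–O–C(Br)=CH–CH2CH2–ring A) | Br/C1=C\CCc2ccc(cc2)Oc2cc(ccc2OCc2ccccc2)CCc2cccc(c2)O1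
F5 | step 7 | 4-{4-[2-(benzyloxy)-5-[2-(3-hydroxyphenyl)ethyl]phenoxy]phenyl}butan-2-one | Oc1cccc(CCc2ccc(OCc3ccccc3)c(Oc3ccc(CCC(C)=O)cc3)c2)c1
F6 | step 7 | 1,1,1-trifluoro-6-{4-[2-(benzyloxy)-5-[2-(3-hydroxyphenyl)ethyl]phenoxy]phenyl}hexane-2,4-dione | Oc1cccc(CCc2ccc(OCc3ccccc3)c(Oc3ccc(CCC(=O)CC(=O)C(F)(F)F)cc3)c2)c1
F7 | step 7 | 1-diazo-4-{4-[2-(benzyloxy)-5-[2-(3-hydroxyphenyl)ethyl]phenoxy]phenyl}butan-2-one | Oc1cccc(CCc2ccc(OCc3ccccc3)c(Oc3ccc(CCC(=O)C=[N+]=[N-])cc3)c2)c1
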